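**Strategy.** Everything rests on the C4–C4a bond of the dihydrocoumarin, the bond from the benzo-ring carbon para to the C7 oxygen to the benzylic stereocentre. The precursor is an acyclic aryl (E)-caffeate in which the lactone ester O1–C2 already exists and tethers the electron-rich arene to the caffeoyl β-carbon. A confined chiral Brønsted acid then effects an enantioselective 6-endo Friedel–Crafts hydroarylation that closes the lactone ring and sets C4 in one operation. The step exploits the C7 oxygen para to C4a (nucleophile) and the C4' oxygen of the catechol ring para to C4 (cation stabilisation). One global desilylation follows.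

Key step: step 6

Remark on the chemistry: the target is (4R). The sense of induction of the chiral acid in step 6 cannot be predicted with confidence, so the catalyst enantiomer that delivers (R)-11 is assumed to be found in a short screen of both antipodes. Compounds 1, 3 and 7 are taken as commercial. TBS = tert-butyldimethylsilyl.

**Step 1**
Reactants: 1 4-(benzyloxy)-2-hydroxybenzaldehyde
Product: 2 4-(benzyloxy)-2-(TBS-oxy)benzaldehyde
Conditions: TBSCl, imidazole, DMF, rt
Reagents that add atoms: tert-butyldimethylsilyl chloride, CC(C)(C)[Si](C)(C)Cl
Why: Standard imidazole-promoted O-silylation of a phenol should cap the only free hydroxyl, the one ortho to the formyl group, so that this oxygen (the later C7–OH) stays masked until the last step.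

**Step 2**
Reactants: 2 4-(benzyloxy)-2-(TBS-oxy)benzaldehyde; 3 (3,4-dimethoxybenzyl)triphenylphosphonium bromide
Product: 5 tert-butyl{5-(benzyloxy)-2-[2-(3,4-dimethoxyphenyl)ethenyl]phenoxy}dimethylsilane (E/Z mixture), via ylide 4 (not isolated)
Conditions: 3, NaN(SiMe3)2, THF, 0 °C; then 2, −78 °C to rt
Reagents that add atoms: none
Why: Wittig olefination of an aromatic aldehyde with a semi-stabilised benzylic ylide should give the stilbene as an E/Z mixture, which is of no consequence because the double bond is saturated in step 3.

**Step 3**
Reactants: 5 stilbene (E/Z mixture)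
Product: 6 3-(TBS-oxy)-4-[2-(3,4-dimethoxyphenyl)ethyl]phenol
Conditions: H2 (1 atm), Pd/C (10 wt%), EtOAc, rt
Reagents that add atoms: none
Why: Heterogeneous catalytic hydrogenation should saturate the stilbene and hydrogenolyse the aryl benzyl ether in one operation, while the aryl silyl ether and the methyl ethers are inert in neutral EtOAc, which leaves free only the hydroxyl para to the side chain.

**Step 4**
Reactants: 7 caffeic acid, (E)-3-(3,4-dihydroxyphenyl)prop-2-enoic acid
Product: 9 (E)-3-[3,4-bis(TBS-oxy)phenyl]prop-2-enoic acid, via silyl ester 8 (not isolated)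
Conditions: TBSCl (3.5 equiv), imidazole, DMF, rt; then AcOH/THF/H2O, rt
Reagents that add atoms: tert-butyldimethylsilyl chloride, CC(C)(C)[Si](C)(C)Cl
Why: Exhaustive silylation of both phenols and the carboxylic acid, followed by chemoselective hydrolysis of the far more labile silyl ester, should leave the catechol as its bis-silyl ether with the E alkene untouched.

**Step 5**
Reactants: 6 3-(TBS-oxy)-4-[2-(3,4-dimethoxyphenyl)ethyl]phenol; 9 (E)-3-[3,4-bis(TBS-oxy)phenyl]prop-2-enoic acid
Product: 10 3-(TBS-oxy)-4-[2-(3,4-dimethoxyphenyl)ethyl]phenyl (E)-3-[3,4-bis(TBS-oxy)phenyl]prop-2-enoate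
Conditions: EDC·HCl, DMAP (cat.), CH2Cl2, 0 °C to rt
Reagents that add atoms: none
Why: Steglich esterification of the single free phenol of 6 with acid 9 should give the aryl cinnamate without any question of regiochemistry, and the mild carbodiimide conditions spare the silyl ethers and the E alkene.

**Step 6**
Reactants: 10 aryl (E)-caffeate
Product: 11 (4R)-4-[3,4-bis(TBS-oxy)phenyl]-7-(TBS-oxy)-6-[2-(3,4-dimethoxyphenyl)ethyl]-3,4-dihydro-2H-chromen-2-one
Conditions: chiral IDPi acid [imidodiphosphorimidate from two 3,3'-bis(3,5-bis(trifluoromethyl)phenyl)-BINOL units, N-SO2CF3 groups] (5 mol%), CHCl3 (0.02 M), −20 °C to rt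
Reagents that add atoms: none
Why: Proposed new method: the strong confined acid protonates the ester carbonyl of 10, giving a cation delocalised to C4 and to the para silyloxy oxygen of the catechol ring that stays paired with the chiral IDPi anion, and the benzo-ring carbon ortho to the ester oxygen and para to the OTBS group attacks C4; loss of the ring proton and ketonisation of the resulting ketene hemiacetal return the acid. The closest known reaction types are the racemic strong-acid cyclisation of aryl cinnamates to 4-aryl-3,4-dihydrocoumarins and the IDPi-catalysed asymmetric Nazarov cyclisation of divinyl ketones, intramolecular hydroarylation of olefins and (as the silylated catalyst) Mukaiyama–Michael addition to α,β-unsaturated esters; an enantioselective ring closure of an aryl cinnamate has not been shown. The lactone ring closes in the 6-endo-trig mode through the less stable but accessible E conformer of the aryl ester. The new stereocentre C4 is under catalyst control: the anion pocket shields one face of the planar benzylic cation, and the catalyst enantiomer that delivers (R) is used. Regioselectivity (attack at the unhindered CH para to OTBS, not at the CH between the two oxygens) follows the electronic and steric bias familiar from Pechmann closures of resorcinols, and ring closure is favoured over alkylation of the veratryl ring or of a second molecule by the six-membered transition state and high dilution.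

**Step 7**
Reactants: 11 tris-silylated (4R)-lactone
Product: 12 (4R)-4-(3,4-dihydroxyphenyl)-7-hydroxy-6-[2-(3,4-dimethoxyphenyl)ethyl]-3,4-dihydro-2H-chromen-2-one
Conditions: Bu4NF, AcOH, THF, 0 °C
Reagents that add atoms: none
Why: Fluoride-mediated cleavage of the three aryl silyl ethers, buffered with AcOH so that no phenoxide persists to open the aryl lactone or let the catechol oxidise, should release the target, and C4 is not acidic and keeps its (R) configuration.

**Compound list**
1 | 4-(benzyloxy)-2-hydroxybenzaldehyde | O=Cc1ccc(OCc2ccccc2)cc1O | starting material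
2 | 4-(benzyloxy)-2-[(tert-butyldimethylsilyl)oxy]benzaldehyde | O=Cc1ccc(OCc2ccccc2)cc1O[Si](C)(C)C(C)(C)C | intermediate
3 | (3,4-dimethoxybenzyl)triphenylphosphonium bromide | COc1ccc(C[P+](c2ccccc2)(c2ccccc2)c2ccccc2)cc1OC.[Br-] | starting material
4 | (3,4-dimethoxybenzylidene)triphenylphosphorane (ylide, not isolated) | COc1ccc(C=P(c2ccccc2)(c2ccccc2)c2ccccc2)cc1OC | intermediate
5 | tert-butyl{5-(benzyloxy)-2-[2-(3,4-dimethoxyphenyl)ethenyl]phenoxy}dimethylsilane (E/Z mixture, geometry not defined) | COc1ccc(C=Cc2ccc(OCc3ccccc3)cc2O[Si](C)(C)C(C)(C)C)cc1OC | intermediate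
6 | 3-[(tert-butyldimethylsilyl)oxy]-4-[2-(3,4-dimethoxyphenyl)ethyl]phenol | COc1ccc(CCc2ccc(O)cc2O[Si](C)(C)C(C)(C)C)cc1OC | intermediate
7 | caffeic acid, (E)-3-(3,4-dihydroxyphenyl)prop-2-enoic acid | OC(=O)/C=C/c1ccc(O)c(O)c1 | starting material
8 | tert-butyldimethylsilyl (E)-3-{3,4-bis[(tert-butyldimethylsilyl)oxy]phenyl}prop-2-enoate (not isolated) | CC(C)(C)[Si](C)(C)OC(=O)/C=C/c1ccc(O[Si](C)(C)C(C)(C)C)c(O[Si](C)(C)C(C)(C)C)c1 | intermediate
9 | (E)-3-{3,4-bis[(tert-butyldimethylsilyl)oxy]phenyl}prop-2-enoic acid | OC(=O)/C=C/c1ccc(O[Si](C)(C)C(C)(C)C)c(O[Si](C)(C)C(C)(C)C)c1 | intermediate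
10 | 3-[(tert-butyldimethylsilyl)oxy]-4-[2-(3,4-dimethoxyphenyl)ethyl]phenyl (E)-3-{3,4-bis[(tert-butyldimethylsilyl)oxy]phenyl}prop-2-enoate | COc1ccc(CCc2ccc(OC(=O)/C=C/c3ccc(O[Si](C)(C)C(C)(C)C)c(O[Si](C)(C)C(C)(C)C)c3)cc2O[Si](C)(C)C(C)(C)C)cc1OC | intermediate
11 | (4R)-4-{3,4-bis[(tert-butyldimethylsilyl)oxy]phenyl}-7-[(tert-butyldimethylsilyl)oxy]-6-[2-(3,4-dimethoxyphenyl)ethyl]-3,4-dihydro-2H-chromen-2-one | COc1ccc(CCc2cc3c(cc2O[Si](C)(C)C(C)(C)C)OC(=O)C[C@@H]3c2ccc(O[Si](C)(C)C(C)(C)C)c(O[Si](C)(C)C(C)(C)C)c2)cc1OC | intermediate
12 | (4R)-4-(3,4-dihydroxyphenyl)-7-hydroxy-6-[2-(3,4-dimethoxyphenyl)ethyl]-3,4-dihydro-2H-chromen-2-one | COc1ccc(CCc2cc3c(cc2O)OC(=O)C[C@@H]3c2ccc(O)c(O)c2)cc1OC | target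

**Step count.** Total steps: 7. Longest linear sequence: 6 (steps 1, 2, 3, 5, 6, 7).

**Steps most likely to fail**

1. Step 6 (bears "Proposed new method:"). The chiral anion may discriminate the two faces of the cation only weakly, or the product may lose enantiomeric purity by reversible ring opening under the strong acid. Closure may also be slow because the aryl ester rests in its Z conformer, which would let Fries-type acyl migration or intermolecular alkylation compete. The fallback uses known chemistry, sets out from 6 and 9 and comes back at 11. Acid 9 is treated with pivaloyl chloride and iPr2NEt in THF to give, in the flask, the mixed pivalic anhydride F1. A chiral aminoindanol-derived N-mesityl triazolium salt with further iPr2NEt converts it into the α,β-unsaturated acyl azolium. Phenol 6 then adds through its ring carbon para to OTBS, and the adduct lactonises with release of the carbene to give 11. This is the known carbene-catalysed annulation of unsaturated acyl azoliums with naphthols and electron-rich phenols; it forms the same C–C bond between two molecules and closes the ring by acyl transfer.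

2. Step 7. Fluoride or a transient phenoxide may open the aryl lactone, cleavage of the hindered silyl ethers may stay incomplete, and the free catechol may oxidise in air during work-up. The fallback sets out from 11 and comes back at 12, and accepts ring opening instead of avoiding it. HCl in MeOH at rt should cleave all three silyl ethers and methanolyse the lactone to methyl (3R)-3-(3,4-dihydroxyphenyl)-3-{2,4-dihydroxy-5-[2-(3,4-dimethoxyphenyl)ethyl]phenyl}propanoate F2. Catalytic TsOH in warm toluene should then relactonise F2 onto the only ortho hydroxyl, with loss of methanol, to give 12. The stereocentre is not touched.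

3. Step 2. The ylide or the amide base may attack silicon of the ortho silyl ether, or the silyl group may transfer to the betaine oxygen, so that the protecting group is lost and conversion stalls. The fallback sets out from 1 and comes back at 5, and reverses the order of olefination and protection. Aldehyde 1 as its sodium phenoxide is treated with ylide 4 in excess (from 3 and NaN(SiMe3)2, THF) to give the stilbene phenol 5-(benzyloxy)-2-[2-(3,4-dimethoxyphenyl)ethenyl]phenol F3 as an E/Z mixture. Silylation of F3 with TBSCl and imidazole in DMF then gives 5.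

**Further compounds**
F1 | step 6 | mixed anhydride of 9 with pivalic acid, (E)-3-{3,4-bis[(tert-butyldimethylsilyl)oxy]phenyl}prop-2-enoic pivalic anhydride | CC(C)(C)C(=O)OC(=O)/C=C/c1ccc(O[Si](C)(C)C(C)(C)C)c(O[Si](C)(C)C(C)(C)C)c1
F2 | step 7 | methyl (3R)-3-(3,4-dihydroxyphenyl)-3-{2,4-dihydroxy-5-[2-(3,4-dimethoxyphenyl)ethyl]phenyl}propanoate | COc1ccc(CCc2cc(c(O)cc2O)[C@H](CC(=O)OC)c2ccc(O)c(O)c2)cc1OC
F3 | step 2 | 5-(benzyloxy)-2-[2-(3,4-dimethoxyphenyl)ethenyl]phenol (E/Z mixture) | COc1ccc(C=Cc2ccc(OCc3ccccc3)cc2O)cc1OC
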